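Ring A is disconnected at C1–C2 and C3–C4. It hides a four-membered ring: C1 (C=O), C6, C5 (OMe) and the quaternary C4 (OMe) are oxidised exactly as in a 3,4-dimethoxycyclobut-2-enone, and C2, C3 plus the allyl group are a 2-metalated penta-1,4-diene. In one flask the alkenyllithium adds to C1, the strained cyclobutenoxide opens, the trienolate recloses and the dienolate is silylated, which builds ring A, two C–C bonds and the stereocentre C4. The precursor is a 4-alkyl-3,4-dimethoxycyclobutenone (ketene plus methoxyacetylene) whose side chain already carries C7 and C8 from an Evans syn-aldol.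

Key step: step 9

Numbering used: ring A is C1 (C=O), C2 (allyl), C3 (=CH), C4 (quaternary, OMe), C5 (OMe), C6 (=CH); the side chain is C8 (CH–CH3) and C7 (CH–OAc, aryl). In this numbering the target is (4R,7R,8R). The (R)-auxiliary syn-aldol gives (2R,3R), which maps onto (7R,8R).

Remark on the chemistry: methoxyacetylene is taken as a purchasable reagent (cold solution). The α-carbon of 9–13 and 15 and the ring sp3 carbon of 17 are carried as epimer mixtures, because this carbon (C4) becomes trigonal before it is finally set in step 9.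

Step 1
Reactants: 1 3,4-dimethoxybenzaldehyde; 2 (4R)-4-benzyl-3-propanoyl-1,3-oxazolidin-2-one
Product: 5 (4R)-4-benzyl-3-[(2R,3R)-3-(3,4-dimethoxyphenyl)-3-hydroxy-2-methylpropanoyl]-1,3-oxazolidin-2-one, via dibutylboron (Z)-enolate 3 (not isolated), via dibutylboron aldolate 4 (not isolated)
Conditions: 2, Bu2BOTf, i-Pr2NEt, CH2Cl2, 0 °C; 1, −78 → 0 °C; pH 7 buffer, MeOH, 30% H2O2, 0 °C
Reagents that add atoms: none
Why: Evans syn-aldol, in which the (Z)-boron enolate reacts through a closed Zimmerman–Traxler chair with one enolate face shielded by the benzyl group of the (R)-auxiliary, so that C8 and C7 are set as (2R,3R) with methyl and hydroxyl syn.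

Step 2
Reactants: 5 aldol adduct
Product: 6 (4R)-4-benzyl-3-[(2R,3R)-3-(tert-butyldimethylsilyloxy)-3-(3,4-dimethoxyphenyl)-2-methylpropanoyl]-1,3-oxazolidin-2-one
Conditions: TBSOTf, 2,6-lutidine, CH2Cl2, −78 → 0 °C
Reagents that add atoms: tert-butyldimethylsilyl trifluoromethanesulfonate, CC(C)(C)[Si](C)(C)OS(=O)(=O)C(F)(F)F
Why: O-silylation with a silyl triflate and a hindered pyridine base is fast in the cold, blocks retro-aldol, and installs a bulky ether that tolerates organolithium reagents and later differentiates the two faces of C4.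

Step 3
Reactants: 6 silyl ether
Product: 7 (2S,3R)-3-(tert-butyldimethylsilyloxy)-3-(3,4-dimethoxyphenyl)-2-methylpropan-1-ol
Conditions: LiBH4, MeOH (1 equiv), THF, 0 °C
Reagents that add atoms: none
Why: Reductive removal of the auxiliary with LiBH4 attacks the exocyclic imide carbonyl and should give the primary alcohol without epimerising C8 or touching the silyl ether (the descriptor at C8 changes only through priorities).

Step 4
Reactants: 7 primary alcohol
Product: 8 (2R,3R)-3-(tert-butyldimethylsilyloxy)-3-(3,4-dimethoxyphenyl)-2-methylpropanal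
Conditions: Dess–Martin periodinane, pyridine, CH2Cl2, 0 → 20 °C; used crude
Reagents that add atoms: none
Why: Dess–Martin oxidation under buffered, non-basic conditions stops at the aldehyde and avoids enolisation at C8 and β-elimination of the silyloxy group.

Step 5
Reactants: 8 aldehyde
Product: 9 tert-butyl{[(1R,2R,3RS)-4,4,4-trichloro-1-(3,4-dimethoxyphenyl)-2-methyl-3-(trimethylsilyloxy)butyl]oxy}dimethylsilane
Conditions: Me3SiCCl3, Bu4NOAc (5 mol %), THF, −20 → 0 °C
Reagents that add atoms: trimethyl(trichloromethyl)silane, C[Si](C)(C)C(Cl)(Cl)Cl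
Why: Acetate-initiated 1,2-addition of the trichloromethyl group from silicon to the aldehyde runs cold and almost neutral, so C8 should not epimerise, and the new carbinol centre may be a mixture because it is erased at the ketene stage.

Step 6
Reactants: 9 silylated trichloromethyl carbinol
Product: 13 (2RS,3S,4R)-4-(tert-butyldimethylsilyloxy)-4-(3,4-dimethoxyphenyl)-2-methoxy-3-methylbutanoic acid, via trichloromethyl carbinol 10 (not isolated), via gem-dichloro epoxide 11 (not isolated), via α-methoxy acid chloride 12 (not isolated)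
Conditions: KOH, MeOH, 0 → 45 °C; then H2O; citric acid to pH 4
Reagents that add atoms: methanol, CO; potassium hydroxide, [K+].[OH-]
Why: Jocic–Reeve reaction, in which base removes the O-trimethylsilyl group, the alkoxide closes to the gem-dichloro epoxide, methoxide opens it by SN2 at the carbinol carbon and the acyl chloride is hydrolysed at once in the basic medium, giving the one-carbon-homologated α-methoxy acid while the hindered silyl ether and C7/C8 stay untouched.

Step 7
Reactants: 13 α-methoxy acid; 14 methoxyacetylene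
Product: 17 4-[(1R,2R)-1-(tert-butyldimethylsilyloxy)-1-(3,4-dimethoxyphenyl)propan-2-yl]-3,4-dimethoxycyclobut-2-en-1-one (both epimers at the ring sp3 carbon), via acyloxypyridinium iodide 15 (not isolated), via methoxy ketene 16 (not isolated)
Conditions: 2-chloro-1-methylpyridinium iodide (1.5 equiv), 14 (4 equiv), MeCN; 13 and Et3N (3 equiv) added slowly, 20 → 45 °C, sealed vessel
Reagents that add atoms: none
Why: Ketene generation from a carboxylic acid by Mukaiyama activation, in which the carboxylate displaces chloride from the pyridinium salt and Et3N eliminates 1-methyl-2-pyridone from the activated ester under non-acidic conditions that spare the benzylic silyl ether, followed by [2+2] ketene–alkyne cycloaddition of the ynol ether with its unsubstituted carbon on the ketene carbonyl carbon, which gives the 3-methoxycyclobutenone regiochemistry.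

Step 8
Reactants: 18 2,3-dibromopropene
Product: 19 2-bromopenta-1,4-diene
Conditions: vinylmagnesium bromide, CuI (5 mol %), THF, −20 → 0 °C; distillation
Reagents that add atoms: vinylmagnesium bromide, C=C[Mg]Br
Why: Copper-catalysed allylic substitution by the vinyl Grignard reagent takes place at the allylic bromide only and leaves the vinylic bromide for the later lithium–bromine exchange.

Step 9
Reactants: 17 cyclobutenone; 19 2-bromopenta-1,4-diene
Product: 24 (4R)-2-allyl-4-[(1R,2R)-1-(tert-butyldimethylsilyloxy)-1-(3,4-dimethoxyphenyl)propan-2-yl]-4,5-dimethoxy-1-(trimethylsilyloxy)cyclohexa-1,5-diene, via 2-lithiopenta-1,4-diene 20 (not isolated), via lithium cyclobutenoxide 21 (not isolated), via lithium trienolate 22 (not isolated), via lithium cyclohexadienolate 23 (not isolated)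
Conditions: 19, t-BuLi (2 equiv), Et2O, −78 °C; 17 in THF, −78 °C; warm to 25 °C (40 °C if closure is slow); then Me3SiCl, Et3N, −78 → 0 °C; non-aqueous work-up, used crude
Reagents that add atoms: chlorotrimethylsilane, C[Si](C)(C)Cl
Why: Proposed new method: lithium–bromine exchange (the second equivalent of t-BuLi consumes the t-BuBr formed) gives the alkenyllithium, which adds 1,2 to the strained carbonyl C1 from the face away from the bulky side chain on C4, so that the new alkoxide is trans to the C4 methoxy group; on warming, the cyclobutenoxide undergoes strain-releasing, alkoxide-accelerated conrotatory 4π opening of the C1–C4 bond with both oxygen substituents rotating outward, and the 3-oxido-hexatriene C3=C2–C1=C6–C5=C4 closes ring A by disrotatory 6π electrocyclisation between C3 and C4 before Me3SiCl silylates the dienolate on oxygen. The closest known chemistry is the 1,2-addition of alkenyllithiums to 3-alkoxycyclobutenones and the oxyanion-driven ring-opening and reclosure cascades of squarate-derived cyclobutenoxides; new is their use on a 4,4-disubstituted 3-methoxycyclobutenone to give a cyclohexadienolate with a quaternary carbon. The only new stereocentre, C4, is set in the 6π closure under control of C8: allylic 1,3-strain holds the C8–H bond in the plane of C4=C5, and C3 should bond to the face of C4 that carries the C8 methyl group, anti to the aryl(silyloxy)methyl branch, which corresponds to (4R). The step needs 1,2- and not 1,4-addition (hard organolithium, low temperature, strained carbonyl), the cis arrangement of C2 and C5 across C1=C6 (outward rotation of the oxido group) and one-sided attack at C4 (biased only by C8 and the bulky silyl ether, the uncertain point). Both epimers of 17 converge on the same trienolate because the ring carbon that opens becomes trigonal.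

Step 10
Reactants: 24 silyl dienol ether
Product: 25 (4R)-2-allyl-4-[(1R,2R)-1-(tert-butyldimethylsilyloxy)-1-(3,4-dimethoxyphenyl)propan-2-yl]-4,5-dimethoxycyclohexa-2,5-dien-1-one
Conditions: Pd(OAc)2 (1.1 equiv), MeCN, 20 °C
Reagents that add atoms: none
Why: Saegusa–Ito oxidation, in which divalent palladium converts the silyl enol ether into a palladium enolate at C2 and β-hydride elimination of the ring hydrogen at C3 should give the cross-conjugated dienone and zerovalent palladium, as is usual for palladium enolates of 2-substituted cycloalkanones, with C4, C7 and C8 untouched.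

Step 11
Reactants: 25 dienone silyl ether
Product: 26 (4R)-2-allyl-4-[(1R,2R)-1-(3,4-dimethoxyphenyl)-1-hydroxypropan-2-yl]-4,5-dimethoxycyclohexa-2,5-dien-1-one
Conditions: HF·pyridine, pyridine, THF, 0 → 20 °C; used at once
Reagents that add atoms: none
Why: Pyridine-buffered HF·pyridine cleaves the silyl ether under weakly acidic conditions, so the C7 hydroxyl is never an alkoxide and its conjugate addition to C3 of the dienone is held back, while the vinylogous ester and the tertiary methyl ether should survive.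

Step 12
Reactants: 26 hydroxy dienone
Product: 27 (1R,2R)-1-(3,4-dimethoxyphenyl)-2-[(1R)-1,2-dimethoxy-4-oxo-5-(prop-2-en-1-yl)cyclohexa-2,5-dien-1-yl]propyl acetate (CNP0159267.1)
Conditions: Ac2O, pyridine, 4-(dimethylamino)pyridine (cat.), CH2Cl2, 0 °C
Reagents that add atoms: acetic anhydride, CC(=O)OC(C)=O
Why: Nucleophile-catalysed acylation of the secondary benzylic alcohol is fast at 0 °C, leaves little time for oxa-Michael cyclisation and changes no stereocentre.

Compound list
1 | 3,4-dimethoxybenzaldehyde | COc1ccc(C=O)cc1OC | starting material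
2 | (4R)-4-benzyl-3-propanoyl-1,3-oxazolidin-2-one | CCC(=O)N1[C@H](Cc2ccccc2)COC1=O | starting material
3 | (4R)-4-benzyl-3-[(1Z)-1-(dibutylboranyloxy)prop-1-en-1-yl]-1,3-oxazolidin-2-one | C/C=C(\OB(CCCC)CCCC)N1[C@H](Cc2ccccc2)COC1=O | intermediate
4 | (4R)-4-benzyl-3-[(2R,3R)-3-(dibutylboranyloxy)-3-(3,4-dimethoxyphenyl)-2-methylpropanoyl]-1,3-oxazolidin-2-one | O=C1OC[C@@H](Cc2ccccc2)N1C(=O)[C@H](C)[C@@H](OB(CCCC)CCCC)c3ccc(OC)c(OC)c3 | intermediate
5 | (4R)-4-benzyl-3-[(2R,3R)-3-(3,4-dimethoxyphenyl)-3-hydroxy-2-methylpropanoyl]-1,3-oxazolidin-2-one | O=C1OC[C@@H](Cc2ccccc2)N1C(=O)[C@H](C)[C@@H](O)c3ccc(OC)c(OC)c3 | intermediate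
6 | (4R)-4-benzyl-3-[(2R,3R)-3-(tert-butyldimethylsilyloxy)-3-(3,4-dimethoxyphenyl)-2-methylpropanoyl]-1,3-oxazolidin-2-one | O=C1OC[C@@H](Cc2ccccc2)N1C(=O)[C@H](C)[C@@H](O[Si](C)(C)C(C)(C)C)c3ccc(OC)c(OC)c3 | intermediate
7 | (2S,3R)-3-(tert-butyldimethylsilyloxy)-3-(3,4-dimethoxyphenyl)-2-methylpropan-1-ol | OC[C@H](C)[C@@H](O[Si](C)(C)C(C)(C)C)c1ccc(OC)c(OC)c1 | intermediate
8 | (2R,3R)-3-(tert-butyldimethylsilyloxy)-3-(3,4-dimethoxyphenyl)-2-methylpropanal | O=C[C@H](C)[C@@H](O[Si](C)(C)C(C)(C)C)c1ccc(OC)c(OC)c1 | intermediate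
9 | tert-butyl{[(1R,2R,3RS)-4,4,4-trichloro-1-(3,4-dimethoxyphenyl)-2-methyl-3-(trimethylsilyloxy)butyl]oxy}dimethylsilane | ClC(Cl)(Cl)C(O[Si](C)(C)C)[C@H](C)[C@@H](O[Si](C)(C)C(C)(C)C)c1ccc(OC)c(OC)c1 | intermediate
10 | (2RS,3S,4R)-4-(tert-butyldimethylsilyloxy)-1,1,1-trichloro-4-(3,4-dimethoxyphenyl)-3-methylbutan-2-ol | ClC(Cl)(Cl)C(O)[C@H](C)[C@@H](O[Si](C)(C)C(C)(C)C)c1ccc(OC)c(OC)c1 | intermediate
11 | tert-butyl{[(1R,2S)-2-(3,3-dichlorooxiran-2-yl)-1-(3,4-dimethoxyphenyl)propyl]oxy}dimethylsilane | ClC1(Cl)OC1[C@H](C)[C@@H](O[Si](C)(C)C(C)(C)C)c2ccc(OC)c(OC)c2 | intermediate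
12 | (2RS,3S,4R)-4-(tert-butyldimethylsilyloxy)-4-(3,4-dimethoxyphenyl)-2-methoxy-3-methylbutanoyl chloride | ClC(=O)C(OC)[C@H](C)[C@@H](O[Si](C)(C)C(C)(C)C)c1ccc(OC)c(OC)c1 | intermediate
13 | (2RS,3S,4R)-4-(tert-butyldimethylsilyloxy)-4-(3,4-dimethoxyphenyl)-2-methoxy-3-methylbutanoic acid | OC(=O)C(OC)[C@H](C)[C@@H](O[Si](C)(C)C(C)(C)C)c1ccc(OC)c(OC)c1 | intermediate
14 | methoxyacetylene | C#COC | starting material
15 | 2-{[(2RS,3S,4R)-4-(tert-butyldimethylsilyloxy)-4-(3,4-dimethoxyphenyl)-2-methoxy-3-methylbutanoyl]oxy}-1-methylpyridin-1-ium iodide | C[n+]1ccccc1OC(=O)C(OC)[C@H](C)[C@@H](O[Si](C)(C)C(C)(C)C)c1ccc(OC)c(OC)c1.[I-] | intermediate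
16 | (3R,4R)-4-(tert-butyldimethylsilyloxy)-4-(3,4-dimethoxyphenyl)-2-methoxy-3-methylbut-1-en-1-one | O=C=C(OC)[C@H](C)[C@@H](O[Si](C)(C)C(C)(C)C)c1ccc(OC)c(OC)c1 | intermediate
17 | 4-[(1R,2R)-1-(tert-butyldimethylsilyloxy)-1-(3,4-dimethoxyphenyl)propan-2-yl]-3,4-dimethoxycyclobut-2-en-1-one | O=C1C=C(OC)C1(OC)[C@H](C)[C@@H](O[Si](C)(C)C(C)(C)C)c2ccc(OC)c(OC)c2 | intermediate
18 | 2,3-dibromopropene | C=C(Br)CBr | starting material
19 | 2-bromopenta-1,4-diene | C=C(Br)CC=C | intermediate
20 | 2-lithiopenta-1,4-diene | [Li]C(=C)CC=C | intermediate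
21 | lithium 4-[(1R,2R)-1-(tert-butyldimethylsilyloxy)-1-(3,4-dimethoxyphenyl)propan-2-yl]-3,4-dimethoxy-1-(penta-1,4-dien-2-yl)cyclobut-2-en-1-olate | [Li+].[O-]C1(C(=C)CC=C)C=C(OC)C1(OC)[C@H](C)[C@@H](O[Si](C)(C)C(C)(C)C)c2ccc(OC)c(OC)c2 | intermediate
22 | lithium (3E,5Z,7R,8R)-8-(tert-butyldimethylsilyloxy)-8-(3,4-dimethoxyphenyl)-5,6-dimethoxy-7-methyl-2-(prop-2-en-1-yl)octa-1,3,5-trien-3-olate (trienolate C3=C2–C1(OLi)=C6–C5(OMe)=C4(OMe)–C8 in ring A numbering; oxido group trans to C5, side chain cis to C6) | [Li+].[O-]/C(C(=C)CC=C)=C/C(OC)=C(OC)\[C@H](C)[C@@H](O[Si](C)(C)C(C)(C)C)c1ccc(OC)c(OC)c1 | intermediate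
23 | lithium (4R)-2-allyl-4-[(1R,2R)-1-(tert-butyldimethylsilyloxy)-1-(3,4-dimethoxyphenyl)propan-2-yl]-4,5-dimethoxycyclohexa-1,5-dien-1-olate | C=CCC1=C([O-])C=C(OC)[C@](OC)([C@H](C)[C@@H](O[Si](C)(C)C(C)(C)C)c2ccc(OC)c(OC)c2)C1.[Li+] | intermediate
24 | (4R)-2-allyl-4-[(1R,2R)-1-(tert-butyldimethylsilyloxy)-1-(3,4-dimethoxyphenyl)propan-2-yl]-4,5-dimethoxy-1-(trimethylsilyloxy)cyclohexa-1,5-diene | C=CCC1=C(O[Si](C)(C)C)C=C(OC)[C@](OC)([C@H](C)[C@@H](O[Si](C)(C)C(C)(C)C)c2ccc(OC)c(OC)c2)C1 | intermediate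
25 | (4R)-2-allyl-4-[(1R,2R)-1-(tert-butyldimethylsilyloxy)-1-(3,4-dimethoxyphenyl)propan-2-yl]-4,5-dimethoxycyclohexa-2,5-dien-1-one | C=CCC1=C[C@@](OC)([C@H](C)[C@@H](O[Si](C)(C)C(C)(C)C)c2ccc(OC)c(OC)c2)C(OC)=CC1=O | intermediate
26 | (4R)-2-allyl-4-[(1R,2R)-1-(3,4-dimethoxyphenyl)-1-hydroxypropan-2-yl]-4,5-dimethoxycyclohexa-2,5-dien-1-one | C=CCC1=C[C@@](OC)([C@H](C)[C@@H](O)c2ccc(OC)c(OC)c2)C(OC)=CC1=O | intermediate
27 | (1R,2R)-1-(3,4-dimethoxyphenyl)-2-[(1R)-1,2-dimethoxy-4-oxo-5-(prop-2-en-1-yl)cyclohexa-2,5-dien-1-yl]propyl acetate | C=CCC1=C[C@@](OC)([C@H](C)[C@@H](OC(C)=O)c2ccc(OC)c(OC)c2)C(OC)=CC1=O | target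

Total step count: 12. Longest linear sequence: 11 steps (steps 1–7 and 9–12); step 8 is a one-step side branch.

Steps most likely to fail

1. Step 9 (proposed new method). The cyclobutenoxide may not open cleanly, or the trienolate, which carries the bulky side chain on the inside at C4, may close too slowly and be lost to proton transfer or oligomerisation. Closure may also take place on both faces of C4 and give the wrong epimer.
Fallback (known chemistry): ring A would be made by oxidative dearomatisation of a para-alkylphenol with a trivalent iodine reagent in methanol. This does not branch from a numbered intermediate: it is a separate line from purchasable materials and comes back to the route at target 27. The imide (4S)-4-benzyl-3-{[2-methoxy-4-(prop-2-en-1-yloxy)phenyl]acetyl}-1,3-oxazolidin-2-one F1, from the arylacetic acid and the (S)-auxiliary, would be methylated (NaN(SiMe3)2, MeI, THF, −78 °C) to the (2S)-propanoyl imide F2. LiBH4 would then give the (2S)-2-arylpropan-1-ol F3 and Dess–Martin periodinane the (2S)-2-arylpropanal F4. Felkin–Anh addition of 3,4-dimethoxyphenylmagnesium bromide (Et2O, −78 °C) should favour the (1R,2S)-1,2-diarylpropan-1-ol F5, which is acetylated (Ac2O, pyridine) to the acetate F6. Aromatic Claisen rearrangement (N,N-diethylaniline, 190 °C) should move the allyl group mainly to the less hindered ortho position and give the phenol F7. PhI(OAc)2 in MeOH at 0 °C would then add methanol at the alkyl-bearing para carbon and give 27 together with its C4 epimer F8, to be separated by chromatography.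

2. Step 7. Elimination from the hindered activated ester may be slow, so that it is diverted to the symmetrical anhydride or the ketene dimerises, and the volatile, acid-sensitive ynol ether may polymerise or escape before it traps the ketene.
Fallback: sets out from acid 13 and comes back at 17. The ketene 16 is generated in the same way, but in the presence of an excess of 1,1-dimethoxyethene, a non-volatile and more nucleophilic partner. The [2+2] adduct is the 2,3,3-trimethoxycyclobutanone F9, and elimination of methanol (pyridinium p-toluenesulfonate, warm benzene) would give the enol ether 17.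

3. Step 11. Once the C7 hydroxyl is free, it can add to C3 of the dienone (five-membered-ring oxa-Michael closure) during desilylation or work-up.
Fallback: sets out from 24 and comes back at 27, changing the order so that a free hydroxyl never faces the dienone. HF·pyridine on 24 would cleave both silyl groups and give the hydroxy enone F10, which has no acceptor at C3. Acetylation (Ac2O, pyridine, 4-(dimethylamino)pyridine) would give the acetate F11, soft enolisation (Me3SiOTf, Et3N, CH2Cl2, 0 °C) the silyl dienol ether F12, and Pd(OAc)2 in MeCN the target 27 directly.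

Further compounds
F1 | step 9 | (4S)-4-benzyl-3-{[2-methoxy-4-(prop-2-en-1-yloxy)phenyl]acetyl}-1,3-oxazolidin-2-one | C=CCOc1ccc(CC(=O)N2[C@@H](Cc3ccccc3)COC2=O)c(OC)c1
F2 | step 9 | (4S)-4-benzyl-3-{(2S)-2-[2-methoxy-4-(prop-2-en-1-yloxy)phenyl]propanoyl}-1,3-oxazolidin-2-one | C[C@@H](c1ccc(OCC=C)cc1OC)C(=O)N1[C@@H](Cc2ccccc2)COC1=O
F3 | step 9 | (2S)-2-[2-methoxy-4-(prop-2-en-1-yloxy)phenyl]propan-1-ol | C[C@@H](c1ccc(OCC=C)cc1OC)CO
F4 | step 9 | (2S)-2-[2-methoxy-4-(prop-2-en-1-yloxy)phenyl]propanal | C[C@@H](c1ccc(OCC=C)cc1OC)C=O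
F5 | step 9 | (1R,2S)-1-(3,4-dimethoxyphenyl)-2-[2-methoxy-4-(prop-2-en-1-yloxy)phenyl]propan-1-ol | C[C@@H](c1ccc(OCC=C)cc1OC)[C@@H](O)c1ccc(OC)c(OC)c1
F6 | step 9 | (1R,2S)-1-(3,4-dimethoxyphenyl)-2-[2-methoxy-4-(prop-2-en-1-yloxy)phenyl]propyl acetate | C[C@@H](c1ccc(OCC=C)cc1OC)[C@@H](OC(C)=O)c1ccc(OC)c(OC)c1
F7 | step 9 | (1R,2S)-1-(3,4-dimethoxyphenyl)-2-[4-hydroxy-2-methoxy-5-(prop-2-en-1-yl)phenyl]propyl acetate | C[C@@H](c1cc(CC=C)c(O)cc1OC)[C@@H](OC(C)=O)c1ccc(OC)c(OC)c1
F8 | step 9 | (1R,2R)-1-(3,4-dimethoxyphenyl)-2-[(1S)-1,2-dimethoxy-4-oxo-5-(prop-2-en-1-yl)cyclohexa-2,5-dien-1-yl]propyl acetate | C=CCC1=C[C@](OC)([C@H](C)[C@@H](OC(C)=O)c2ccc(OC)c(OC)c2)C(OC)=CC1=O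
F9 | step 7 | 2-[(1R,2R)-1-(tert-butyldimethylsilyloxy)-1-(3,4-dimethoxyphenyl)propan-2-yl]-2,3,3-trimethoxycyclobutan-1-one | O=C1CC(OC)(OC)C1(OC)[C@H](C)[C@@H](O[Si](C)(C)C(C)(C)C)c2ccc(OC)c(OC)c2
F10 | step 11 | (4R,6RS)-4-[(1R,2R)-1-(3,4-dimethoxyphenyl)-1-hydroxypropan-2-yl]-3,4-dimethoxy-6-(prop-2-en-1-yl)cyclohex-2-en-1-one | C=CCC1C[C@@](OC)([C@H](C)[C@@H](O)c2ccc(OC)c(OC)c2)C(OC)=CC1=O
F11 | step 11 | (1R,2R)-1-(3,4-dimethoxyphenyl)-2-[(1R,5RS)-1,2-dimethoxy-4-oxo-5-(prop-2-en-1-yl)cyclohex-2-en-1-yl]propyl acetate | C=CCC1C[C@@](OC)([C@H](C)[C@@H](OC(C)=O)c2ccc(OC)c(OC)c2)C(OC)=CC1=O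
F12 | step 11 | (1R,2R)-1-(3,4-dimethoxyphenyl)-2-[(1R)-1,2-dimethoxy-5-(prop-2-en-1-yl)-4-(trimethylsilyloxy)cyclohexa-2,4-dien-1-yl]propyl acetate | C=CCC1=C(O[Si](C)(C)C)C=C(OC)[C@](OC)([C@H](C)[C@@H](OC(C)=O)c2ccc(OC)c(OC)c2)C1
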